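Assumption: compounds 11, 14 and 15 are carried as mixtures of epimers at the quaternary carbon and (14, 15) at the tertiary carbinol. Only the silyloxy-bearing carbon is drawn with a configuration, because both undefined centres become sp2 in step 10.

**Retrosynthetic overview**
1. The target comes from the C-10 alcohol of the eleven-membered ring by angelate esterification and one fluoride deprotection. That alcohol comes from the C-10 ketone by reagent-controlled reduction.
2. The eleven-membered ring comes from a Grob fragmentation (ring expansion) of a bicyclo[5.4.0]undecene. The shared bond between the tertiary carbinol and the quaternary carbon bearing CH2OMs breaks, giving C=O and the exocyclic C=CH2 together.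
3. The seven-membered ring comes from ring-closing metathesis, which fixes the enoate geometry, after Barbier addition of a 2-(bromomethyl)acrylate to the six-membered ketone.
4. The six-membered ketone comes from a desymmetrising hydrosilylation (sets C-6) of an achiral 2,2-disubstituted 5,5-dimethylcyclohexane-1,3-dione. That dione is built by Mukaiyama–Michael addition, Dieckmann closure and hydroxymethylation.
5. Order of ring formation: six-membered (Dieckmann), then seven-membered (metathesis), then eleven-membered (fragmentation of the shared bond).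

**Route**

Step 1
Reactants: 1 hex-5-enoyl chloride; 2 (2-methylprop-1-en-1-yl)magnesium bromide
Product: 3 2-methylnona-2,8-dien-4-one
Conditions: CuI (5 mol %), THF, −40 °C
Reagents that add atoms: none
Why: Copper-catalysed acylation of the alkenyl Grignard reagent by the acid chloride stops at the ketone, because the β,β-disubstituted enone formed is a poor acceptor (Grignard–acid chloride ketone synthesis).

Step 2
Reactants: 4 methyl acetate
Product: 5 tert-butyl[(1-methoxyethenyl)oxy]dimethylsilane
Conditions: LiN(iPr)2, THF, −78 °C; TBSCl, DMPU, −78 °C to rt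
Reagents that add atoms: tert-butyldimethylsilyl chloride, CC(C)(C)[Si](C)(C)Cl
Why: O-silylation of the lithium ester enolate in the presence of DMPU gives the ketene silyl acetal (enolate trapping).

Step 3
Reactants: 3 2-methylnona-2,8-dien-4-one; 5 tert-butyl[(1-methoxyethenyl)oxy]dimethylsilane
Product: 6 methyl 3,3-dimethyl-5-oxodec-9-enoate
Conditions: TiCl4 (1.0 equiv), CH2Cl2, −78 °C; H2O
Reagents that add atoms: none
Why: In this Mukaiyama–Michael addition TiCl4 activates the β,β-dimethyl enone and the small ketene silyl acetal builds the gem-dimethyl quaternary carbon without touching the terminal alkene.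

Step 4
Reactants: 6 methyl 3,3-dimethyl-5-oxodec-9-enoate
Product: 7 2-(but-3-en-1-yl)-5,5-dimethylcyclohexane-1,3-dione
Conditions: KOtBu, THF, 0 °C to rt; 1 M HCl
Reagents that add atoms: none
Why: This Dieckmann-type intramolecular Claisen condensation is driven by the stabilised 1,3-dione enolate, and only C-6 of the keto ester can close a six-membered ring.

Step 5
Reactants: 7 2-(but-3-en-1-yl)-5,5-dimethylcyclohexane-1,3-dione; 8 formaldehyde
Product: 9 2-(but-3-en-1-yl)-2-(hydroxymethyl)-5,5-dimethylcyclohexane-1,3-dione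
Conditions: 37% aq. HCHO (5 equiv), NaHCO3 (10 mol %), THF, rt
Reagents that add atoms: none
Why: Aldol addition (hydroxymethylation) of the enolised dione occurs at C-2, since O-attack is reversible and the adduct has no α-hydrogen and cannot dehydrate.

Step 6
Reactants: 9 2-(but-3-en-1-yl)-2-(hydroxymethyl)-5,5-dimethylcyclohexane-1,3-dione
Product: 10 [1-(but-3-en-1-yl)-4,4-dimethyl-2,6-dioxocyclohexyl]methyl methanesulfonate
Conditions: MsCl, Et3N, CH2Cl2, −20 °C
Reagents that add atoms: methanesulfonyl chloride, CS(=O)(=O)Cl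
Why: Sulfonylation of the primary alcohol is fast, and the neopentyl, fully substituted neighbour rules out both β-elimination and substitution of the mesylate.

Step 7
Reactants: 10 [1-(but-3-en-1-yl)-4,4-dimethyl-2,6-dioxocyclohexyl]methyl methanesulfonate
Product: 11 [(2S)-1-(but-3-en-1-yl)-2-{[tert-butyl(dimethyl)silyl]oxy}-4,4-dimethyl-6-oxocyclohexyl]methyl methanesulfonate (both C-1 epimers)
Conditions: tBuMe2SiH (1.1 equiv), (R)-diphenylprolinol-derived B-(o-tolyl)oxazaborolidinium triflimide (10 mol %), toluene, −40 °C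
Reagents that add atoms: tert-butyldimethylsilane, C[SiH](C)C(C)(C)C
Why: Proposed new method: an enantioselective, desymmetrising carbonyl hydrosilylation in which the cationic oxazaborolidinium ion binds one of the two enantiotopic C=O groups through the lone pair anti to the quaternary carbon, the Si–H bond delivers hydride to the exposed face (the R catalyst is chosen by analogy with the CBS model, large group = quaternary carbon, to give the S carbinol) and the nascent silylium ion is captured by the boron-bound alkoxide, which frees the catalyst and leaves the alcohol already protected without ever forming a free alkoxide that could fragment the γ-mesylate; the remaining carbonyl is then too hindered to react, both epimers at the quaternary carbon carry the same S carbinol centre, and the closest known reaction types are oxazaborolidinium- or B(C6F5)3-catalysed hydrosilylation of simple ketones and the CBS borane desymmetrisation of 2,2-disubstituted cyclic 1,3-diketones.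

Step 8
Reactants: 12 2-(bromomethyl)prop-2-enoic acid
Product: 13 2-(trimethylsilyl)ethyl 2-(bromomethyl)prop-2-enoate
Conditions: Me3SiCH2CH2OH, DCC, DMAP (5 mol %), CH2Cl2, 0 °C
Reagents that add atoms: 2-(trimethylsilyl)ethanol, C[Si](C)(C)CCO
Why: Steglich esterification at 0 °C masks the acid as a fluoride-labile ester without displacing the allylic bromide.

Step 9
Reactants: 11 [(2S)-1-(but-3-en-1-yl)-2-{[tert-butyl(dimethyl)silyl]oxy}-4,4-dimethyl-6-oxocyclohexyl]methyl methanesulfonate; 13 2-(trimethylsilyl)ethyl 2-(bromomethyl)prop-2-enoate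
Product: 14 2-(trimethylsilyl)ethyl 2-{[(3S)-2-(but-3-en-1-yl)-3-{[tert-butyl(dimethyl)silyl]oxy}-1-hydroxy-2-{[(methylsulfonyl)oxy]methyl}-5,5-dimethylcyclohexyl]methyl}prop-2-enoate (epimers at C-1 and C-2)
Conditions: Zn dust, 13 (2.5 equiv), sat. aq. NH4Cl–THF, rt
Reagents that add atoms: none
Why: In this zinc Barbier 2-(alkoxycarbonyl)allylation the aqueous NH4Cl protonates the alkoxide at once, so neither lactonisation nor early fragmentation occurs, and the new carbinol centre may form as a mixture because it becomes C=O in step 10.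

Step 10
Reactants: 14 2-(trimethylsilyl)ethyl 2-{[(3S)-2-(but-3-en-1-yl)-3-{[tert-butyl(dimethyl)silyl]oxy}-1-hydroxy-2-{[(methylsulfonyl)oxy]methyl}-5,5-dimethylcyclohexyl]methyl}prop-2-enoate
Product: 16 2-(trimethylsilyl)ethyl (1E,6S)-6-{[tert-butyl(dimethyl)silyl]oxy}-8,8-dimethyl-5-methylidene-10-oxocycloundec-1-ene-1-carboxylate, via bicyclic hydroxy mesylate 15 (not isolated)
Conditions: second-generation Hoveyda–Grubbs catalyst (5 mol %), toluene (5 mM), 80 °C; then −78 to 0 °C, KN(SiMe3)2 (1.05 equiv)
Reagents that add atoms: none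
Why: Ring-closing metathesis first closes the unstrained seven-membered ring, which can only hold the ring-cis (E) trisubstituted enoate, and deprotonation of the tertiary carbinol then triggers a Grob fragmentation in which the freely rotating CH2–OMs bond aligns anti-periplanar to the shared C1–C7 bond, so that this bond breaks to give the ketone, the exocyclic methylene and the eleven-membered ring from every diastereomer of 15, while oxetane formation at the neopentyl carbon cannot compete and exactly one equivalent of base leaves none to isomerise the β,γ-unsaturated ketone.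

Step 11
Reactants: 16 2-(trimethylsilyl)ethyl (1E,6S)-6-{[tert-butyl(dimethyl)silyl]oxy}-8,8-dimethyl-5-methylidene-10-oxocycloundec-1-ene-1-carboxylate
Product: 17 2-(trimethylsilyl)ethyl (1E,6S,10S)-6-{[tert-butyl(dimethyl)silyl]oxy}-10-hydroxy-8,8-dimethyl-5-methylidenecycloundec-1-ene-1-carboxylate
Conditions: (S)-Me-CBS (20 mol %), catecholborane, toluene, −78 °C; MeOH, then 1 M NaOH wash
Reagents that add atoms: none
Why: In this Corey–Bakshi–Shibata reduction the ketone binds anti to the bulkier neopentyl-type CH2CMe2 branch, so the S catalyst delivers hydride to the face that gives the 10S alcohol, and catecholborane at −78 °C leaves the enoate and the 1,1-disubstituted alkene untouched.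

Step 12
Reactants: 17 2-(trimethylsilyl)ethyl (1E,6S,10S)-6-{[tert-butyl(dimethyl)silyl]oxy}-10-hydroxy-8,8-dimethyl-5-methylidenecycloundec-1-ene-1-carboxylate; 18 (2Z)-2-methylbut-2-enoic acid (angelic acid)
Product: 20 2-(trimethylsilyl)ethyl (1E,6S,10S)-6-{[tert-butyl(dimethyl)silyl]oxy}-8,8-dimethyl-10-{[(2Z)-2-methylbut-2-enoyl]oxy}-5-methylidenecycloundec-1-ene-1-carboxylate, via mixed anhydride 19 (not isolated)
Conditions: 18, 2,4,6-Cl3C6H2COCl, Et3N, toluene, rt; then 17, DMAP, rt to 40 °C
Reagents that add atoms: 2,4,6-trichlorobenzoyl chloride, O=C(Cl)c1c(Cl)cc(Cl)cc1Cl (its atoms stay only in 19)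
Why: Yamaguchi esterification through the mixed anhydride acylates the secondary alcohol with retention at C-10 and, near room temperature, without Z to E isomerisation of the angelate.

Step 13
Reactants: 20 2-(trimethylsilyl)ethyl (1E,6S,10S)-6-{[tert-butyl(dimethyl)silyl]oxy}-8,8-dimethyl-10-{[(2Z)-2-methylbut-2-enoyl]oxy}-5-methylidenecycloundec-1-ene-1-carboxylate
Product: 21 (1E,6S,10S)-6-hydroxy-8,8-dimethyl-10-{[(2Z)-2-methylbut-2-enoyl]oxy}-5-methylidenecycloundec-1-ene-1-carboxylic acid
Conditions: Bu4NF (3 equiv), THF, 0 °C to rt; cold 0.5 M HCl work-up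
Reagents that add atoms: none
Why: Fluoride cleaves the silyl ether and triggers β-elimination of the 2-(trimethylsilyl)ethyl ester in one operation (global desilylation), which leaves the hindered angelate, both alkenes and both stereocentres untouched.

**Compound list**
1 | hex-5-enoyl chloride | C=CCCCC(=O)Cl | starting material
2 | (2-methylprop-1-en-1-yl)magnesium bromide | CC(C)=C[Mg]Br | starting material
3 | 2-methylnona-2,8-dien-4-one | CC(C)=CC(=O)CCCC=C | intermediate
4 | methyl acetate | COC(C)=O | starting material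
5 | tert-butyl[(1-methoxyethenyl)oxy]dimethylsilane | C=C(OC)O[Si](C)(C)C(C)(C)C | intermediate
6 | methyl 3,3-dimethyl-5-oxodec-9-enoate | COC(=O)CC(C)(C)CC(=O)CCCC=C | intermediate
7 | 2-(but-3-en-1-yl)-5,5-dimethylcyclohexane-1,3-dione | C=CCCC1C(=O)CC(C)(C)CC1=O | intermediate
8 | formaldehyde | C=O | starting material
9 | 2-(but-3-en-1-yl)-2-(hydroxymethyl)-5,5-dimethylcyclohexane-1,3-dione | C=CCCC1(CO)C(=O)CC(C)(C)CC1=O | intermediate
10 | [1-(but-3-en-1-yl)-4,4-dimethyl-2,6-dioxocyclohexyl]methyl methanesulfonate (achiral) | C=CCCC1(COS(C)(=O)=O)C(=O)CC(C)(C)CC1=O | intermediate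
11 | [(2S)-1-(but-3-en-1-yl)-2-{[tert-butyl(dimethyl)silyl]oxy}-4,4-dimethyl-6-oxocyclohexyl]methyl methanesulfonate (both C-1 epimers) | C=CCCC1(COS(C)(=O)=O)C(=O)CC(C)(C)C[C@@H]1O[Si](C)(C)C(C)(C)C | intermediate
12 | 2-(bromomethyl)prop-2-enoic acid | C=C(CBr)C(=O)O | starting material
13 | 2-(trimethylsilyl)ethyl 2-(bromomethyl)prop-2-enoate | C=C(CBr)C(=O)OCC[Si](C)(C)C | intermediate
14 | 2-(trimethylsilyl)ethyl 2-{[(3S)-2-(but-3-en-1-yl)-3-{[tert-butyl(dimethyl)silyl]oxy}-1-hydroxy-2-{[(methylsulfonyl)oxy]methyl}-5,5-dimethylcyclohexyl]methyl}prop-2-enoate (epimers at C-1 and C-2) | C=CCCC1(COS(C)(=O)=O)C(O)(CC(=C)C(=O)OCC[Si](C)(C)C)CC(C)(C)C[C@@H]1O[Si](C)(C)C(C)(C)C | intermediate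
15 | 2-(trimethylsilyl)ethyl (11S)-11-{[tert-butyl(dimethyl)silyl]oxy}-7-hydroxy-9,9-dimethyl-1-{[(methylsulfonyl)oxy]methyl}bicyclo[5.4.0]undec-4-ene-5-carboxylate (epimers at C-1 and C-7) | CS(=O)(=O)OCC12CCC=C(C(=O)OCC[Si](C)(C)C)CC1(O)CC(C)(C)C[C@@H]2O[Si](C)(C)C(C)(C)C | intermediate
16 | 2-(trimethylsilyl)ethyl (1E,6S)-6-{[tert-butyl(dimethyl)silyl]oxy}-8,8-dimethyl-5-methylidene-10-oxocycloundec-1-ene-1-carboxylate | C=C1CC/C=C(/C(=O)OCC[Si](C)(C)C)CC(=O)CC(C)(C)C[C@@H]1O[Si](C)(C)C(C)(C)C | intermediate
17 | 2-(trimethylsilyl)ethyl (1E,6S,10S)-6-{[tert-butyl(dimethyl)silyl]oxy}-10-hydroxy-8,8-dimethyl-5-methylidenecycloundec-1-ene-1-carboxylate | C=C1CC/C=C(/C(=O)OCC[Si](C)(C)C)C[C@@H](O)CC(C)(C)C[C@@H]1O[Si](C)(C)C(C)(C)C | intermediate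
18 | (2Z)-2-methylbut-2-enoic acid (angelic acid) | C/C=C(/C)C(=O)O | starting material
19 | (2Z)-2-methylbut-2-enoic 2,4,6-trichlorobenzoic anhydride | C/C=C(/C)C(=O)OC(=O)c1c(Cl)cc(Cl)cc1Cl | intermediate
20 | 2-(trimethylsilyl)ethyl (1E,6S,10S)-6-{[tert-butyl(dimethyl)silyl]oxy}-8,8-dimethyl-10-{[(2Z)-2-methylbut-2-enoyl]oxy}-5-methylidenecycloundec-1-ene-1-carboxylate | C=C1CC/C=C(/C(=O)OCC[Si](C)(C)C)C[C@@H](OC(=O)/C(C)=C\C)CC(C)(C)C[C@@H]1O[Si](C)(C)C(C)(C)C | intermediate
21 | (1E,6S,10S)-6-hydroxy-8,8-dimethyl-10-{[(2Z)-2-methylbut-2-enoyl]oxy}-5-methylidenecycloundec-1-ene-1-carboxylic acid | C=C1CC/C=C(/C(=O)O)C[C@@H](OC(=O)/C(C)=C\C)CC(C)(C)C[C@@H]1O | target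

**Step count and risks**

Total step count: 13.

Longest linear sequence: 11 steps (1, 3, 4, 5, 6, 7, 9, 10, 11, 12, 13).

The three steps most likely to fail are 7, 9 and 11.

**Step 7, the proposed new reaction.**
- Traces of free triflimide and the silane could form an achiral silyl triflimide that reduces the dione without selectivity.
- The doubly neopentyl carbonyl may also be too slow at low temperature.
- The fallback sets out from 10 and uses known chemistry.
- CBS desymmetrisation with (R)-Me-CBS (10 mol %) and catecholborane in toluene at −60 °C gives the hydroxy ketone [(2S)-1-(but-3-en-1-yl)-2-hydroxy-4,4-dimethyl-6-oxocyclohexyl]methyl methanesulfonate F1.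
- This is silylated under non-basic conditions (TBSOTf, 2,6-lutidine, CH2Cl2, −78 °C) and comes back to the route at 11, at the cost of one extra step.

**Step 9.**
- The ketone of 11 is flanked by a quaternary carbon, a bulky silyloxy group and the axial methyl of the gem-dimethyl unit, so the ester-stabilised allylzinc reagent may not add.
- The fallback changes the order of events and sets out from 10 together with 13.
- The flatter dione, which is more electrophilic through its second carbonyl, is allylated first (Zn, aq. NH4Cl–THF). This gives the racemic ketol 2-(trimethylsilyl)ethyl 2-{[2-(but-3-en-1-yl)-1-hydroxy-2-{[(methylsulfonyl)oxy]methyl}-5,5-dimethyl-3-oxocyclohexyl]methyl}prop-2-enoate F2.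
- Catalyst-controlled reduction of the remaining ketone with (R)-Me-CBS and catecholborane gives the diol 2-(trimethylsilyl)ethyl 2-{[(3S)-2-(but-3-en-1-yl)-1,3-dihydroxy-2-{[(methylsulfonyl)oxy]methyl}-5,5-dimethylcyclohexyl]methyl}prop-2-enoate F3.
- One equivalent of TBSOTf with 2,6-lutidine at −78 °C silylates only the secondary alcohol, coming back to the route at 14.

**Step 11.**
- Both flanks of the ketone are CH2 groups, so the catalyst may discriminate poorly and give a mixture at C-10.
- The fallback sets out from 16 and no longer relies on facial selectivity.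
- NaBH4 in MeOH at −20 °C gives both C-10 alcohols, which are separable diastereomers because C-6 is fixed.
- The 10S isomer is 17 and continues as planned.
- The epimer 2-(trimethylsilyl)ethyl (1E,6S,10R)-6-{[tert-butyl(dimethyl)silyl]oxy}-10-hydroxy-8,8-dimethyl-5-methylidenecycloundec-1-ene-1-carboxylate F4 is esterified with 18 under Mitsunobu conditions (PPh3, DIAD, toluene, 0 °C) with inversion.
- Both epimers therefore come back to the route at 20.

Further compounds
F1 | step 7 | [(2S)-1-(but-3-en-1-yl)-2-hydroxy-4,4-dimethyl-6-oxocyclohexyl]methyl methanesulfonate (both C-1 epimers) | C=CCCC1(COS(C)(=O)=O)C(=O)CC(C)(C)C[C@@H]1O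
F2 | step 9 | 2-(trimethylsilyl)ethyl 2-{[2-(but-3-en-1-yl)-1-hydroxy-2-{[(methylsulfonyl)oxy]methyl}-5,5-dimethyl-3-oxocyclohexyl]methyl}prop-2-enoate (racemic) | C=CCCC1(COS(C)(=O)=O)C(=O)CC(C)(C)CC1(O)CC(=C)C(=O)OCC[Si](C)(C)C
F3 | step 9 | 2-(trimethylsilyl)ethyl 2-{[(3S)-2-(but-3-en-1-yl)-1,3-dihydroxy-2-{[(methylsulfonyl)oxy]methyl}-5,5-dimethylcyclohexyl]methyl}prop-2-enoate | C=CCCC1(COS(C)(=O)=O)C(O)(CC(=C)C(=O)OCC[Si](C)(C)C)CC(C)(C)C[C@@H]1O
F4 | step 11 | 2-(trimethylsilyl)ethyl (1E,6S,10R)-6-{[tert-butyl(dimethyl)silyl]oxy}-10-hydroxy-8,8-dimethyl-5-methylidenecycloundec-1-ene-1-carboxylate | C=C1CC/C=C(/C(=O)OCC[Si](C)(C)C)C[C@H](O)CC(C)(C)C[C@@H]1O[Si](C)(C)C(C)(C)C
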